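**Retrosynthetic overview**
1. Target 25 comes from Swern oxidation of the 11,12-bis(silyl ether) 24. The ester bond joins alcohol 18 and acid 22, which is made from anisole and acrylic acid.
2. Alcohol 18 comes from triol 17, and 17 comes from the tricyclic γ-lactone 15 by LiAlH4 reduction and allylic oxidation of C12.
3. Lactone 15 comes from the key oxidative ring contraction of the trans-fused 6-7 hydroxy enone 12, in which C10 shifts from C11 to C9. This forms ring B last.
4. Enone 12 comes from ring-closing metathesis of diene 9, which forms the seven-membered ring second, followed by a redox adjustment.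
5. Diene 9 comes from an asymmetric conjugate addition/aldol sequence on enone 4. Ring A is formed first, by Robinson annulation of 1 and 2.

Assumption: C1–C12 are drimane labels of the target (C11 is the formyl carbon on C9, C12 the formyl carbon on C8). α/β refer to the usual drimane drawing with the C10 methyl β. The ligand enantiomer in step 2 is the one that gives the 5α-H series shown.

**Step 1**
Reactants: 1 isobutyraldehyde; 2 pent-1-en-3-one
Product: 4 2,4,4-trimethylcyclohex-2-en-1-one, via keto aldehyde 3 (not isolated)
Conditions: cat. H2SO4, toluene, reflux, Dean–Stark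
Reagents that add atoms: none
Why: Acid-catalysed Michael addition followed by intramolecular aldol condensation (Robinson annulation) is the standard one-pot entry to 4,4-dimethylcyclohexenones, and no stereocentre is formed.

**Step 2**
Reactants: 4 2,4,4-trimethylcyclohex-2-en-1-one; 5 4-bromo-2-methylbut-1-ene; 6 acrolein
Product: 9 2-(1-hydroxyallyl)-2,4,4-trimethyl-3-(3-methylbut-3-enyl)cyclohexanone (C5: H α; C10: CH3 β; C11 epimers), via Grignard reagent 7 (not isolated), via magnesium enolate 8 (not isolated)
Conditions: 5, Mg, Et2O, reflux; Cu(OTf)2 (3 mol %), chiral hydroxyalkyl-imidazolinium hexafluorophosphate (NHC precursor, 4 mol %), 4, Et2O, −30 °C; then 6, −78 °C; aq NH4Cl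
Reagents that add atoms: none
Why: In this copper–NHC-catalysed asymmetric conjugate addition of an alkyl Grignard reagent to an α-methyl cyclic enone with aldol trapping, the catalyst sets C5, acrolein attacks enolate 8 anti to the new side chain so the C10 quaternary centre is trans, and the C11 carbinol epimers are inconsequential because C11 is oxidised in step 5.

**Step 3**
Reactants: 9 keto alcohol diene
Product: 10 trans-fused 6-7 bicyclic keto allylic alcohol (C1 ketone; seven-membered ring C10-C11H(OH)-C9H=C8(CH3)-C7-C6-C5; 5α-H; 10β-CH3)
Conditions: second-generation Hoveyda–Grubbs catalyst RuCl2(SIMes)(=CH-C6H4-2-O-i-Pr) (5 mol %), toluene, 80 °C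
Reagents that add atoms: none
Why: Ring-closing metathesis of a vinyl carbinol with a 1,1-disubstituted alkene gives trisubstituted cycloheptenes reliably, the trans arrangement of the two chains is compatible with a seven-membered ring, and no stereocentre changes.

**Step 4**
Reactants: 10 bicyclic keto allylic alcohol
Product: 11 1β,11-diol of the 6-7 bicycle
Conditions: NaBH4, MeOH, 0 °C
Reagents that add atoms: none
Why: Borohydride delivers hydride axially from the α face, opposite the axial C10 methyl (as in Wieland–Miescher-type ketones), which gives the equatorial 1β-alcohol.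

**Step 5**
Reactants: 11 diol
Product: 12 1β-hydroxy enone (C11 ketone conjugated with C9=C8)
Conditions: activated MnO2 (15 equiv), CH2Cl2, rt
Reagents that add atoms: none
Why: MnO2 oxidises only the allylic carbinol at C11 and leaves the saturated 1β-alcohol untouched (chemoselective allylic oxidation).

**Step 6 (key step)**
Reactants: 12 1β-hydroxy enone
Product: 15 drim-7-en-11,1β-olide (γ-lactone O-C1/C11=O; 5α-H; 9α-H; 10β-CH3), via dienyl methyl ether 13 (not isolated), via hydroxy methyl ester 14 (not isolated)
Conditions: PhI(OAc)2 (1.1 equiv), HC(OMe)3/MeOH, cat. H2SO4, 0 °C to rt; then H2O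
Reagents that add atoms: water, O
Why: Proposed new method: a vinylogous oxidative ring contraction in which acid and orthoformate convert 12 into dienyl ether 13 (the only possible enolisation, since C10 is quaternary), the trivalent-iodine electrophile attacks the nucleophilic terminus of 13, methanol adds to the C11 oxocarbenium ion, and loss of the very good leaving group iodobenzene from the allyl system is pushed by the alkoxy groups on C11, so that the only carbon substituent able to move, quaternary C10, shifts from C11 to C9 with retention at C10, contracting the seven-membered ring to ring B, placing the alkene at C7=C8 and giving ester 14; the 1β-hydroxyl can lactonise only with a 9β-carboxyl group, so acid-mediated equilibration at C9 funnels material to the 9α-H lactone 15; the closest known reaction types are the PhI(OAc)2- or Tl(NO3)3-mediated oxidative ring contraction of cyclic ketones and 1,2-aryl shift of aryl ketones in acidic trimethyl orthoformate and the quasi-Favorskii (semibenzilic) rearrangement, none of which has been shown in vinylogous form on a cycloheptenone.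

**Step 7**
Reactants: 15 lactone
Product: 16 drim-7-ene-1β,11-diol
Conditions: LiAlH4, THF, 0 °C to rt; Fieser work-up
Reagents that add atoms: none
Why: Hydride reduction of a γ-lactone to the diol is routine, and C9 is no longer epimerisable afterwards.

**Step 8**
Reactants: 16 diol
Product: 17 drim-7-ene-1β,11,12-triol
Conditions: SeO2 (0.3 equiv), t-BuOOH (2.5 equiv), CH2Cl2, 0 °C to rt
Reagents that add atoms: tert-butyl hydroperoxide, CC(C)(C)OO
Why: Riley allylic oxidation attacks the substituents on the more substituted alkene carbon C8 in the order CH3 before CH, so C12 is hydroxylated as in the drimenol series, and no stereocentre is touched.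

**Step 9**
Reactants: 17 triol
Product: 18 11,12-bis(triethylsilyl) ether of 17 (1β-OH free)
Conditions: Et3SiCl (2.1 equiv), imidazole, CH2Cl2, −20 °C
Reagents that add atoms: chlorotriethylsilane, CC[Si](Cl)(CC)CC
Why: The two primary alcohols silylate far faster than the neopentyl secondary 1β-alcohol (selective silylation).

**Step 10**
Reactants: 19 anisole; 20 acrylic acid
Product: 22 (E)-4-methoxycinnamic acid, via 4-bromoanisole 21 (not isolated)
Conditions: NBS (1.0 equiv), MeCN, rt; then 20, Pd(OAc)2 (2 mol %), P(o-tol)3 (4 mol %), Et3N, 90 °C; aq HCl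
Reagents that add atoms: none
Why: Para-selective electrophilic bromination of anisole followed in the same pot by a Mizoroki–Heck reaction gives the E-cinnamic acid.

**Step 11**
Reactants: 18 bis(silyl ether) alcohol; 22 (E)-4-methoxycinnamic acid
Product: 24 1β-(E)-4-methoxycinnamate of 18, via mixed anhydride 23 (not isolated)
Conditions: 22, 2,4,6-trichlorobenzoyl chloride, Et3N, toluene, rt; then 18, DMAP, 60 °C
Reagents that add atoms: none
Why: Yamaguchi esterification acylates hindered secondary alcohols with retention at C1 and leaves the silyl ethers and alkenes untouched.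

**Step 12**
Reactants: 24 ester bis(silyl ether)
Product: 25 target, 1β-(E)-4-methoxycinnamoyloxy-polygodial
Conditions: (COCl)2, DMSO, CH2Cl2, −78 to −40 °C; Et3N, −78 to 0 °C
Reagents that add atoms: none
Why: Swern conditions convert primary triethylsilyl ethers directly into aldehydes, both positions are activated before base is added so no lactol or lactone forms, and the cold, brief exposure to base preserves the 9β-formyl configuration.

**Compound list**
1 | isobutyraldehyde | CC(C)C=O | starting material
2 | pent-1-en-3-one | CCC(=O)C=C | starting material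
3 | 2,2-dimethyl-5-oxoheptanal | O=CC(C)(C)CCC(=O)CC | intermediate
4 | 2,4,4-trimethylcyclohex-2-en-1-one | CC1=CC(C)(C)CCC1=O | intermediate
5 | 4-bromo-2-methylbut-1-ene | C=C(C)CCBr | starting material
6 | acrolein | C=CC=O | starting material
7 | (3-methylbut-3-enyl)magnesium bromide | C=C(C)CC[Mg]Br | intermediate
8 | bromomagnesium enolate of the conjugate adduct (5α-H) | CC1=C(O[Mg]Br)CCC(C)(C)[C@@H]1CCC(C)=C | intermediate
9 | keto alcohol diene (5α-H; 10β-CH3; C11 epimers) | O=C1CCC(C)(C)[C@H](CCC(C)=C)[C@@]1(C)C(O)C=C | intermediate
10 | trans-fused 6-7 keto allylic alcohol | O=C1CCC(C)(C)[C@@H]2CCC(C)=CC(O)[C@@]12C | intermediate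
11 | 6-7 bicyclic 1β,11-diol | O[C@@H]1CCC(C)(C)[C@@H]2CCC(C)=CC(O)[C@@]12C | intermediate
12 | 6-7 bicyclic 1β-hydroxy enone | O[C@@H]1CCC(C)(C)[C@@H]2CCC(C)=CC(=O)[C@@]12C | intermediate
13 | dienyl methyl ether of 12 | O[C@@H]1CCC(C)(C)[C@@H]2CC=C(C)C=C(OC)[C@@]12C | intermediate
14 | methyl 1β-hydroxydrim-7-en-11-oate | O[C@@H]1CCC(C)(C)[C@@H]2CC=C(C)[C@H](C(=O)OC)[C@@]12C | intermediate
15 | drim-7-en-11,1β-olide | O1[C@@H]2CCC(C)(C)[C@@H]3CC=C(C)[C@H](C1=O)[C@@]23C | intermediate
16 | drim-7-ene-1β,11-diol | O[C@@H]1CCC(C)(C)[C@@H]2CC=C(C)[C@H](CO)[C@@]12C | intermediate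
17 | drim-7-ene-1β,11,12-triol | O[C@@H]1CCC(C)(C)[C@@H]2CC=C(CO)[C@H](CO)[C@@]12C | intermediate
18 | 11,12-bis(triethylsilyloxy)drim-7-en-1β-ol | O[C@@H]1CCC(C)(C)[C@@H]2CC=C(CO[Si](CC)(CC)CC)[C@H](CO[Si](CC)(CC)CC)[C@@]12C | intermediate
19 | anisole | COc1ccccc1 | starting material
20 | acrylic acid | C=CC(=O)O | starting material
21 | 4-bromoanisole | COc1ccc(Br)cc1 | intermediate
22 | (E)-4-methoxycinnamic acid | COc1ccc(/C=C/C(=O)O)cc1 | intermediate
23 | (E)-4-methoxycinnamic 2,4,6-trichlorobenzoic anhydride | COc1ccc(/C=C/C(=O)OC(=O)c2c(Cl)cc(Cl)cc2Cl)cc1 | intermediate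
24 | 1β-(E)-4-methoxycinnamate of 18 | COc1ccc(/C=C/C(=O)O[C@@H]2CCC(C)(C)[C@@H]3CC=C(CO[Si](CC)(CC)CC)[C@H](CO[Si](CC)(CC)CC)[C@@]23C)cc1 | intermediate
25 | 1β-(E)-4-methoxycinnamoyloxy-polygodial | COc1ccc(/C=C/C(=O)O[C@@H]2CCC(C)(C)[C@@H]3CC=C(C=O)[C@H](C=O)[C@@]23C)cc1 | target

**Step count**
Total: 12 steps.
Longest linear sequence: 11 steps (steps 1–9, 11 and 12).

**The three steps most likely to fail**

**Step 2.** The β-carbon of 4 is neopentyl and the enone is α-substituted, so both reactivity and enantioselectivity may fall. The fallback gives up catalytic enantiocontrol. Setting out from 4, the stoichiometric cuprate made from 7 and CuBr·SMe2 adds in the presence of Me3SiCl to give the racemic trimethylsilyl enol ether F1. A BF3·OEt2-mediated Mukaiyama aldol reaction with 6 then gives racemic 9, and steps 3 and 4 are run on the racemate. Chromatography on a chiral stationary phase removes the mirror-image diol F2, and the route is rejoined at 11.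

**Step 6 (the proposed new step).** The iodine reagent may only α- or γ-oxygenate the enone, or the dienyl ether may react at C12. The fallback uses known chemistry and replaces the oxidative shift by a carbene ring contraction. Setting out from 12, kinetic deconjugation (excess LDA, then AcOH at −78 °C) gives the β,γ-unsaturated ketone F3. Trifluoroacetylation (LiHMDS, CF3CO2CH2CF3) gives the α-trifluoroacetyl ketone F4, and detrifluoroacetylative diazo transfer (MsN3, Et3N) gives the α-diazo ketone F5. Photochemical Wolff rearrangement moves C10 to C9 and forms the ketene F6, which is trapped internally by the 1β-hydroxyl. The route comes back at 15.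

**Step 11.** The 1β-alcohol is flanked by the quaternary C10 and the C11 silyloxymethyl group, so acylation may be slow. The fallback builds the cinnamate on the core. Setting out from 18, the small and more reactive acryloyl chloride (Et3N, DMAP, CH2Cl2) gives the 1β-acrylate F7. A Mizoroki–Heck reaction of F7 with 21, isolated from the first half of step 10 (Pd(OAc)2, P(o-tol)3, Et3N, MeCN, 80 °C), comes back at 24.

**Further compounds**
F1 | step 2 | racemic trimethylsilyl enol ether of the conjugate adduct | CC1=C(O[Si](C)(C)C)CCC(C)(C)C1CCC(C)=C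
F2 | step 2 | mirror-image diol (ent-11) | O[C@H]1CCC(C)(C)[C@H]2CCC(C)=CC(O)[C@]12C
F3 | step 6 | β,γ-unsaturated 1β-hydroxy ketone (C7=C8, C9H2) | O[C@@H]1CCC(C)(C)[C@@H]2CC=C(C)CC(=O)[C@@]12C
F4 | step 6 | α-trifluoroacetyl ketone | O[C@@H]1CCC(C)(C)[C@@H]2CC=C(C)C(C(=O)C(F)(F)F)C(=O)[C@@]12C
F5 | step 6 | α-diazo ketone | O[C@@H]1CCC(C)(C)[C@@H]2CC=C(C)C(=[N+]=[N-])C(=O)[C@@]12C
F6 | step 6 | ring-contracted ketene | O[C@@H]1CCC(C)(C)[C@@H]2CC=C(C)C(=C=O)[C@@]12C
F7 | step 11 | 1β-acrylate of 18 | C=CC(=O)O[C@@H]1CCC(C)(C)[C@@H]2CC=C(CO[Si](CC)(CC)CC)[C@H](CO[Si](CC)(CC)CC)[C@@]12C
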